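**Plan**

- Numbering is that of 2H-chromene, with the side chain C1'–C6' counted from C2. The C3=C4 alkene is traced back to the enol triflate of a chroman-3-one. The pyran ring is then cut at C3–C4 and C4–C4a, which removes C4 and leaves a 2,2-disubstituted benzofuran-3(2H)-one. Further cuts fall at C2'–C3' (side chain), C2–C1' (quaternary centre) and O1–C2 (furanone ring).
- The enabling feature is that C2 carries no hydrogen. The six-membered ring is the benzofuranone ring plus one carbon placed between C3 and the arene, the flanking ketone cannot epimerise C2, and a chroman-3-one (or its 4-oxo isomer) can only place its double bond at C3–C4.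
- Forward order: the furanone ring closes first; C2 becomes quaternary by palladium-catalysed decarboxylative allylation; the allyl group is trimmed to an iodoethyl arm; a Negishi coupling joins the (E)-alkenyl iodide at C2'–C3'; one-carbon insertion enlarges the ring; triflation, reduction and desilylation finish.
- Stereochemistry: (S)-C2 comes from the chiral ligand in the allylation and is then carried only through non-enolisable ketones. The (E)-C3'=C4' alkene comes from syn carboalumination of a terminal alkyne and is retained in the coupling.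

Key step: step 12

Assumption: the (S,S)-enantiomer of the ligand in step 5 is written for the (S)-ketone 8 by analogy with related cyclic enol carbonates; the sense of induction is to be checked on 8 and the (R,R)-ligand used if it proves opposite.

**Route**

Step 1
Reactants: 1 2',5'-dihydroxypropiophenone
Product: 2 1-[2-hydroxy-5-(triisopropylsilyloxy)phenyl]propan-1-one
Conditions: TIPSCl (1.05 equiv), imidazole, DMF, 0 °C → rt
Reagents that add atoms: chlorotriisopropylsilane, CC(C)[Si](Cl)(C(C)C)C(C)C
Why: The 2'-hydroxyl is held in a hydrogen bond to the ketone, so imidazole-mediated silylation by the bulky chlorosilane should take place at the free 5'-hydroxyl.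

Step 2
Reactants: 2 1-[2-hydroxy-5-(triisopropylsilyloxy)phenyl]propan-1-one
Product: 3 2-bromo-1-[2-hydroxy-5-(triisopropylsilyloxy)phenyl]propan-1-one (racemic)
Conditions: CuBr2 (2.1 equiv), EtOAc/CHCl3 (1:1), reflux
Reagents that add atoms: copper dibromide, Br[Cu]Br
Why: Copper dibromide α-bromination of aryl alkyl ketones acts through the copper-bound enol and halogenates the CH2 next to the carbonyl rather than the ring; the CHBr centre is racemic and is made planar in step 4.

Step 3
Reactants: 3 2-bromo-1-[2-hydroxy-5-(triisopropylsilyloxy)phenyl]propan-1-one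
Product: 4 2-methyl-5-(triisopropylsilyloxy)benzofuran-3(2H)-one (racemic)
Conditions: NaOAc, EtOH, 60 °C
Reagents that add atoms: none
Why: The phenoxide displaces the α-bromide in a 5-exo-tet intramolecular Williamson etherification, the standard closure of benzofuran-3(2H)-ones from 2'-hydroxy α-halo ketones.

Step 4
Reactants: 4 2-methyl-5-(triisopropylsilyloxy)benzofuran-3(2H)-one; 5 allyl chloroformate
Product: 7 allyl 2-methyl-5-(triisopropylsilyloxy)benzofuran-3-yl carbonate, via sodium enolate 6 (not isolated)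
Conditions: NaN(SiMe3)2, THF, −78 °C; then 5, −78 → 0 °C
Reagents that add atoms: allyl chloroformate (5), C=CCOC(Cl)=O
Why: The aromatic benzofuran-3-olate is acylated at oxygen by the hard chloroformate (enol carbonate formation), which fixes the enolate as a neutral precursor for the allylation.

Step 5
Reactants: 7 allyl 2-methyl-5-(triisopropylsilyloxy)benzofuran-3-yl carbonate
Product: 8 (2S)-2-allyl-2-methyl-5-(triisopropylsilyloxy)benzofuran-3(2H)-one
Conditions: Pd2(dba)3·CHCl3 (2.5 mol %), (S,S)-ANDEN-phenyl Trost ligand (5.5 mol %), 1,4-dioxane, rt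
Reagents that add atoms: none
Why: In this decarboxylative asymmetric allylic alkylation (Tsuji–Trost type) zerovalent palladium ionises the allyl carbonate, CO2 is lost, and the prochiral benzofuran-3-olate attacks the π-allyl complex at C2 inside the chiral ligand pocket, which selects the enolate face and sets C2 as (S), while any O-allyl ether re-ionises and funnels to the C-allyl ketone.

Step 6
Reactants: 8 (2S)-2-allyl-2-methyl-5-(triisopropylsilyloxy)benzofuran-3(2H)-one
Product: 10 2-[(2S)-2-methyl-3-oxo-5-(triisopropylsilyloxy)-2,3-dihydrobenzofuran-2-yl]acetaldehyde, via ozonide 9 (not isolated)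
Conditions: O3 (dosed to consumption of 8), CH2Cl2, −78 °C; then PPh3, −78 °C → rt; used at once
Reagents that add atoms: ozone, [O-][O+]=O
Why: Ozonolysis with phosphine reduction of the ozonide cleaves the terminal alkene far faster than ozone attacks the acyl-deactivated arene, and the neutral work-up avoids enolising the β-aryloxy aldehyde.

Step 7
Reactants: 10 2-[(2S)-2-methyl-3-oxo-5-(triisopropylsilyloxy)-2,3-dihydrobenzofuran-2-yl]acetaldehyde
Product: 11 (2S)-2-(2-hydroxyethyl)-2-methyl-5-(triisopropylsilyloxy)benzofuran-3(2H)-one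
Conditions: NaBH4, MeOH/CH2Cl2, −78 °C
Reagents that add atoms: none
Why: At −78 °C borohydride reduces an unhindered aliphatic aldehyde much faster than an aryl ketone that is flanked by a quaternary carbon and deactivated by the ortho oxygen (chemoselective hydride reduction).

Step 8
Reactants: 11 (2S)-2-(2-hydroxyethyl)-2-methyl-5-(triisopropylsilyloxy)benzofuran-3(2H)-one
Product: 12 (2S)-2-(2-iodoethyl)-2-methyl-5-(triisopropylsilyloxy)benzofuran-3(2H)-one
Conditions: I2, PPh3, imidazole, CH2Cl2, 0 °C → rt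
Reagents that add atoms: iodine, II
Why: Appel-type iodination (Garegg–Samuelsson conditions) converts the primary alcohol through its alkoxyphosphonium salt by SN2 displacement and leaves the ketone, the silyl ether and C2 untouched.

Step 9
Reactants: 13 dihydro-β-ionone
Product: 16 2-(but-3-yn-1-yl)-1,3,3-trimethylcyclohex-1-ene, via lithium enolate 14 (not isolated), via enol phosphate 15 (not isolated)
Conditions: LiN(iPr)2 (1.05 equiv), THF, −78 °C; ClP(O)(OEt)2, −78 °C → rt; LiN(iPr)2 (2.3 equiv), −78 °C → rt; aq NH4Cl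
Reagents that add atoms: none
Why: Kinetic deprotonation of the methyl ketone on the methyl side, O-phosphorylation and base-induced β-elimination of diethyl phosphate is the established one-flask conversion of methyl ketones into terminal alkynes.

Step 10
Reactants: 16 2-(but-3-yn-1-yl)-1,3,3-trimethylcyclohex-1-ene; 17 trimethylaluminium
Product: 19 2-[(3E)-4-iodo-3-methylbut-3-en-1-yl]-1,3,3-trimethylcyclohex-1-ene, via alkenylalane 18 (not isolated)
Conditions: AlMe3 (2 equiv), Cp2ZrCl2 (0.25 equiv), CH2Cl2, 0 °C → rt; then I2, THF, −30 → 0 °C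
Reagents that add atoms: trimethylaluminium (17), C[Al](C)C; iodine, II
Why: Zirconium-catalysed carboalumination (Negishi) adds methyl and aluminium syn across the terminal alkyne with aluminium at the terminus, and iodinolysis with retention gives the (E)-iodide, the tetrasubstituted ring alkene being inert.

Step 11
Reactants: 12 (2S)-2-(2-iodoethyl)-2-methyl-5-(triisopropylsilyloxy)benzofuran-3(2H)-one; 19 2-[(3E)-4-iodo-3-methylbut-3-en-1-yl]-1,3,3-trimethylcyclohex-1-ene
Product: 21 (2S)-2-methyl-2-[(3E)-4-methyl-6-(2,6,6-trimethylcyclohex-1-en-1-yl)hex-3-en-1-yl]-5-(triisopropylsilyloxy)benzofuran-3(2H)-one, via alkylzinc iodide 20 (not isolated)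
Conditions: 12, Zn dust (activated with BrCH2CH2Br and Me3SiCl), LiCl, THF, 40 °C; then 19, PdCl2(dppf) (5 mol %), THF, rt → 45 °C
Reagents that add atoms: none
Why: Zinc inserts into the primary C–I bond without touching the non-enolisable ketone, and the Negishi sp3–sp2 coupling forms C2'–C3' with retention of the (E)-geometry, the bidentate ligand holding back β-hydride elimination.

Step 12
Reactants: 21 (2S)-2-methyl-2-[(3E)-4-methyl-6-(2,6,6-trimethylcyclohex-1-en-1-yl)hex-3-en-1-yl]-5-(triisopropylsilyloxy)benzofuran-3(2H)-one; 22 (trimethylsilyl)diazomethane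
Product: 24 (2S)-2-methyl-2-[(3E)-4-methyl-6-(2,6,6-trimethylcyclohex-1-en-1-yl)hex-3-en-1-yl]-6-(triisopropylsilyloxy)chroman-3-one, via C4-silyl ketone 23 (not isolated)
Conditions: Me3SiCHN2 (1.3 equiv), BF3·OEt2 (1.2 equiv), CH2Cl2, −78 → −40 °C; aq NaHCO3; then 1 M HCl, THF, 0 °C
Reagents that add atoms: (trimethylsilyl)diazomethane (22), C[Si](C)(C)C=[N+]=[N-]
Why: Proposed new method: BF3 binds the C3 carbonyl oxygen of 21, the nucleophilic diazo carbon of 22 adds to C3, and the resulting β-boryloxy diazonium ion loses N2 as the aryl carbon shifts from C3 to the incoming carbon, which thereby becomes C4 bonded to both C3 and C4a. The closest known reaction type is the Lewis-acid-promoted Me3SiCHN2 homologation of 1-indanones, 1-tetralones and other cyclic ketones (a Tiffeneau–Demjanov-type ring expansion), which has not been shown on 2,2-disubstituted benzofuran-3(2H)-ones. The pyran ring is formed by enlargement of the furanone ring from five to six members through this 1,2-shift, not by a cyclisation. No lasting stereocentre is created, since the silyl-bearing C4 of 23 is cleared by protodesilylation, and C2, which has no hydrogen, is either untouched or, should it migrate instead of the aryl carbon, moves with retention. The step needs only chemoselectivity for a single insertion: the Lewis acid favours the shift over closure to the oxirane, the C4 silyl group and the quaternary C2 shield the new ketone from a second insertion, and the alkenes do not react with the diazoalkane in the absence of a carbene-forming metal. Regiochemistry is not critical, because the alternative chroman-4-one would give an enol triflate across the same C3–C4 bond and hence the same alkene in steps 13 and 14.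

Step 13
Reactants: 24 (2S)-2-methyl-2-[(3E)-4-methyl-6-(2,6,6-trimethylcyclohex-1-en-1-yl)hex-3-en-1-yl]-6-(triisopropylsilyloxy)chroman-3-one
Product: 26 (2S)-2-methyl-2-[(3E)-4-methyl-6-(2,6,6-trimethylcyclohex-1-en-1-yl)hex-3-en-1-yl]-6-(triisopropylsilyloxy)-2H-chromen-3-yl trifluoromethanesulfonate, via potassium enolate 25 (not isolated)
Conditions: KN(SiMe3)2, THF, −78 °C; then PhNTf2, −78 → 0 °C
Reagents that add atoms: N-phenylbis(trifluoromethanesulfonimide), O=S(=O)(N(c1ccccc1)S(=O)(=O)C(F)(F)F)C(F)(F)F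
Why: Because C2 is quaternary the ketone can enolise only towards the benzylic C4, so a single enolate forms and is sulfonylated at oxygen (enol triflate formation) without any cationic intermediate that could contract the ring.

Step 14
Reactants: 26 (2S)-2-methyl-2-[(3E)-4-methyl-6-(2,6,6-trimethylcyclohex-1-en-1-yl)hex-3-en-1-yl]-6-(triisopropylsilyloxy)-2H-chromen-3-yl trifluoromethanesulfonate
Product: 27 triisopropyl({(2S)-2-methyl-2-[(3E)-4-methyl-6-(2,6,6-trimethylcyclohex-1-en-1-yl)hex-3-en-1-yl]-2H-chromen-6-yl}oxy)silane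
Conditions: Pd(OAc)2 (5 mol %), PPh3 (10 mol %), HCO2H, Bu3N, DMF, 60 °C
Reagents that add atoms: none
Why: Palladium-catalysed formate reduction of a vinyl triflate (oxidative addition, exchange of triflate for formate, loss of CO2 to the palladium hydride, reductive elimination) replaces OTf by H and leaves the double bond at C3–C4.

Step 15
Reactants: 27 triisopropyl({(2S)-2-methyl-2-[(3E)-4-methyl-6-(2,6,6-trimethylcyclohex-1-en-1-yl)hex-3-en-1-yl]-2H-chromen-6-yl}oxy)silane
Product: 28 (2S)-2-methyl-2-[(3E)-4-methyl-6-(2,6,6-trimethylcyclohex-1-en-1-yl)hex-3-en-1-yl]-2H-chromen-6-ol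
Conditions: Bu4NF, THF, 0 °C; aq NH4Cl
Reagents that add atoms: none
Why: Fluoride cleaves the aryl silyl ether through the strong Si–F bond under conditions that leave the chromene and the side-chain alkenes alone.

**Compound list**

1 | 2',5'-dihydroxypropiophenone | CCC(=O)c1cc(O)ccc1O | starting material
2 | 1-[2-hydroxy-5-(triisopropylsilyloxy)phenyl]propan-1-one | CCC(=O)c1cc(O[Si](C(C)C)(C(C)C)C(C)C)ccc1O | intermediate
3 | 2-bromo-1-[2-hydroxy-5-(triisopropylsilyloxy)phenyl]propan-1-one (racemic) | CC(Br)C(=O)c1cc(O[Si](C(C)C)(C(C)C)C(C)C)ccc1O | intermediate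
4 | 2-methyl-5-(triisopropylsilyloxy)benzofuran-3(2H)-one (racemic) | CC1Oc2ccc(O[Si](C(C)C)(C(C)C)C(C)C)cc2C1=O | intermediate
5 | allyl chloroformate | C=CCOC(Cl)=O | starting material
6 | sodium 2-methyl-5-(triisopropylsilyloxy)benzofuran-3-olate (not isolated) | [Na+].[O-]c1c(C)oc2ccc(O[Si](C(C)C)(C(C)C)C(C)C)cc12 | intermediate
7 | allyl 2-methyl-5-(triisopropylsilyloxy)benzofuran-3-yl carbonate | C=CCOC(=O)Oc1c(C)oc2ccc(O[Si](C(C)C)(C(C)C)C(C)C)cc12 | intermediate
8 | (2S)-2-allyl-2-methyl-5-(triisopropylsilyloxy)benzofuran-3(2H)-one | C=CC[C@@]1(C)C(=O)c2cc(O[Si](C(C)C)(C(C)C)C(C)C)ccc2O1 | intermediate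
9 | (2S)-2-methyl-2-(1,2,4-trioxolan-3-ylmethyl)-5-(triisopropylsilyloxy)benzofuran-3(2H)-one, the ozonide of 8 (not isolated) | C1OC(OO1)C[C@@]2(C)C(=O)c3cc(O[Si](C(C)C)(C(C)C)C(C)C)ccc3O2 | intermediate
10 | 2-[(2S)-2-methyl-3-oxo-5-(triisopropylsilyloxy)-2,3-dihydrobenzofuran-2-yl]acetaldehyde | O=CC[C@@]1(C)C(=O)c2cc(O[Si](C(C)C)(C(C)C)C(C)C)ccc2O1 | intermediate
11 | (2S)-2-(2-hydroxyethyl)-2-methyl-5-(triisopropylsilyloxy)benzofuran-3(2H)-one | OCC[C@@]1(C)C(=O)c2cc(O[Si](C(C)C)(C(C)C)C(C)C)ccc2O1 | intermediate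
12 | (2S)-2-(2-iodoethyl)-2-methyl-5-(triisopropylsilyloxy)benzofuran-3(2H)-one | ICC[C@@]1(C)C(=O)c2cc(O[Si](C(C)C)(C(C)C)C(C)C)ccc2O1 | intermediate
13 | dihydro-β-ionone, 4-(2,6,6-trimethylcyclohex-1-en-1-yl)butan-2-one | CC(=O)CCC1=C(C)CCCC1(C)C | starting material
14 | lithium 4-(2,6,6-trimethylcyclohex-1-en-1-yl)but-1-en-2-olate (not isolated) | [Li+].[O-]C(=C)CCC1=C(C)CCCC1(C)C | intermediate
15 | diethyl 4-(2,6,6-trimethylcyclohex-1-en-1-yl)but-1-en-2-yl phosphate (not isolated) | C=C(OP(=O)(OCC)OCC)CCC1=C(C)CCCC1(C)C | intermediate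
16 | 2-(but-3-yn-1-yl)-1,3,3-trimethylcyclohex-1-ene | C#CCCC1=C(C)CCCC1(C)C | intermediate
17 | trimethylaluminium | C[Al](C)C | starting material
18 | dimethyl[(1E)-2-methyl-4-(2,6,6-trimethylcyclohex-1-en-1-yl)but-1-en-1-yl]alane (not isolated) | CC1=C(CC/C(C)=C/[Al](C)C)C(C)(C)CCC1 | intermediate
19 | 2-[(3E)-4-iodo-3-methylbut-3-en-1-yl]-1,3,3-trimethylcyclohex-1-ene | CC1=C(CC/C(C)=C/I)C(C)(C)CCC1 | intermediate
20 | {2-[(2S)-2-methyl-3-oxo-5-(triisopropylsilyloxy)-2,3-dihydrobenzofuran-2-yl]ethyl}zinc iodide (not isolated) | I[Zn]CC[C@@]1(C)C(=O)c2cc(O[Si](C(C)C)(C(C)C)C(C)C)ccc2O1 | intermediate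
21 | (2S)-2-methyl-2-[(3E)-4-methyl-6-(2,6,6-trimethylcyclohex-1-en-1-yl)hex-3-en-1-yl]-5-(triisopropylsilyloxy)benzofuran-3(2H)-one | CC1=C(CC/C(C)=C/CC[C@@]2(C)C(=O)c3cc(O[Si](C(C)C)(C(C)C)C(C)C)ccc3O2)C(C)(C)CCC1 | intermediate
22 | (trimethylsilyl)diazomethane | C[Si](C)(C)C=[N+]=[N-] | starting material
23 | (2S)-2-methyl-2-[(3E)-4-methyl-6-(2,6,6-trimethylcyclohex-1-en-1-yl)hex-3-en-1-yl]-6-(triisopropylsilyloxy)-4-(trimethylsilyl)chroman-3-one, C4 epimers (not isolated) | CC1=C(CC/C(C)=C/CC[C@@]2(C)C(=O)C([Si](C)(C)C)c3cc(O[Si](C(C)C)(C(C)C)C(C)C)ccc3O2)C(C)(C)CCC1 | intermediate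
24 | (2S)-2-methyl-2-[(3E)-4-methyl-6-(2,6,6-trimethylcyclohex-1-en-1-yl)hex-3-en-1-yl]-6-(triisopropylsilyloxy)chroman-3-one | CC1=C(CC/C(C)=C/CC[C@@]2(C)C(=O)Cc3cc(O[Si](C(C)C)(C(C)C)C(C)C)ccc3O2)C(C)(C)CCC1 | intermediate
25 | potassium (2S)-2-methyl-2-[(3E)-4-methyl-6-(2,6,6-trimethylcyclohex-1-en-1-yl)hex-3-en-1-yl]-6-(triisopropylsilyloxy)-2H-chromen-3-olate (not isolated) | [K+].CC1=C(CC/C(C)=C/CC[C@@]2(C)C([O-])=Cc3cc(O[Si](C(C)C)(C(C)C)C(C)C)ccc3O2)C(C)(C)CCC1 | intermediate
26 | (2S)-2-methyl-2-[(3E)-4-methyl-6-(2,6,6-trimethylcyclohex-1-en-1-yl)hex-3-en-1-yl]-6-(triisopropylsilyloxy)-2H-chromen-3-yl trifluoromethanesulfonate | CC1=C(CC/C(C)=C/CC[C@@]2(C)C(OS(=O)(=O)C(F)(F)F)=Cc3cc(O[Si](C(C)C)(C(C)C)C(C)C)ccc3O2)C(C)(C)CCC1 | intermediate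
27 | triisopropyl({(2S)-2-methyl-2-[(3E)-4-methyl-6-(2,6,6-trimethylcyclohex-1-en-1-yl)hex-3-en-1-yl]-2H-chromen-6-yl}oxy)silane | CC1=C(CC/C(C)=C/CC[C@@]2(C)C=Cc3cc(O[Si](C(C)C)(C(C)C)C(C)C)ccc3O2)C(C)(C)CCC1 | intermediate
28 | (2S)-2-methyl-2-[(3E)-4-methyl-6-(2,6,6-trimethylcyclohex-1-en-1-yl)hex-3-en-1-yl]-2H-chromen-6-ol | CC1=C(CC/C(C)=C/CC[C@@]2(C)C=Cc3cc(O)ccc3O2)C(C)(C)CCC1 | target

**Count**

Total steps: 15. Longest linear sequence: 13 steps (steps 1–8 and 11–15); steps 9 and 10 make the side-chain iodide in parallel.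

**Steps most likely to fail**

Step 12. Addition of the diazo carbon to the hindered, donor-deactivated C3 carbonyl may be slow. Closure of the adduct to the oxirane, or Lewis-acid-induced attack of the C3'=C4' alkene on the activated carbonyl, could then outrun the 1,2-shift. The fallback sets out from 21 and uses the known one-carbon ring enlargement of cyclic ketones through β-oxido carbenoids. LiCHBr2, made from CH2Br2 and lithium 2,2,6,6-tetramethylpiperidide in THF at −78 °C, adds to C3 to give the dibromomethyl carbinol F1. BuLi (2.2 equiv, THF, −78 → 0 °C) then deprotonates the hydroxyl, exchanges one bromine for lithium, and the carbenoid rearranges with aryl shift and loss of LiBr. Aqueous quench should return the route at ketone 24.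

Step 5. Facial discrimination of the planar benzofuran-3-olate inside the ligand pocket may be poor, which would give 8 in low enantiomeric purity. The fallback sets out from 7. Decarboxylative allylation with Pd(PPh3)4 in THF, without a chiral ligand, gives the racemic ketone F2. Preparative chromatography on a chiral stationary phase then separates 8, where the route is rejoined, from its (R)-enantiomer F3, which is discarded.

Step 6. The β-aryloxy aldehyde may enolise and expel the aryloxide, and ring opening followed by reclosure would erode the configuration at C2; ozone may also attack the electron-rich arene. The fallback sets out from 8 and avoids both the aldehyde and ozone. Hydroboration with 9-borabicyclo[3.3.1]nonane in THF gives the B-alkylborane F4, which NaBO3·4H2O oxidises to the primary alcohol F5. TEMPO (catalytic) with PhI(OAc)2 in MeCN/H2O gives the carboxylic acid F6. Photochemical iododecarboxylation (PhI(OAc)2, I2, CH2Cl2, visible light, reflux) removes one carbon and returns the route at iodide 12.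

**Further compounds**

F1 | step 12 | (2S)-3-(dibromomethyl)-2-methyl-2-[(3E)-4-methyl-6-(2,6,6-trimethylcyclohex-1-en-1-yl)hex-3-en-1-yl]-5-(triisopropylsilyloxy)-2,3-dihydrobenzofuran-3-ol (C3 epimers) | CC1=C(CC/C(C)=C/CC[C@@]2(C)C(O)(C(Br)Br)c3cc(O[Si](C(C)C)(C(C)C)C(C)C)ccc3O2)C(C)(C)CCC1
F2 | step 5 | racemic 2-allyl-2-methyl-5-(triisopropylsilyloxy)benzofuran-3(2H)-one | C=CCC1(C)C(=O)c2cc(O[Si](C(C)C)(C(C)C)C(C)C)ccc2O1
F3 | step 5 | (2R)-2-allyl-2-methyl-5-(triisopropylsilyloxy)benzofuran-3(2H)-one | C=CC[C@]1(C)C(=O)c2cc(O[Si](C(C)C)(C(C)C)C(C)C)ccc2O1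
F4 | step 6 | (2S)-2-[3-(9-borabicyclo[3.3.1]nonan-9-yl)propyl]-2-methyl-5-(triisopropylsilyloxy)benzofuran-3(2H)-one | B1(CCC[C@@]4(C)C(=O)c5cc(O[Si](C(C)C)(C(C)C)C(C)C)ccc5O4)C2CCCC1CCC2
F5 | step 6 | (2S)-2-(3-hydroxypropyl)-2-methyl-5-(triisopropylsilyloxy)benzofuran-3(2H)-one | OCCC[C@@]1(C)C(=O)c2cc(O[Si](C(C)C)(C(C)C)C(C)C)ccc2O1
F6 | step 6 | 3-[(2S)-2-methyl-3-oxo-5-(triisopropylsilyloxy)-2,3-dihydrobenzofuran-2-yl]propanoic acid | OC(=O)CC[C@@]1(C)C(=O)c2cc(O[Si](C(C)C)(C(C)C)C(C)C)ccc2O1
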